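In the north-west run [partner] cannot have stayed near its charge, whatever the two equivalents suggest.

| setting | north-west | west | north-east | Tuesday's | Saturday's | Friday's | Wednesday's |
|---|---|---|---|---|---|---|---|
| starting material | 11 mM | 5.5 mM | 8.2 mM | 11 mM (fed, over 12.0 min) | 11 mM | 11 mM | 11 mM |
| partner | 22 mM | 22 mM | 22 mM | 22.0 mM | 22.0 mM | 22.0 mM | 22.0 mM (fed, over 12.0 min) |
| capture agent | 0.55 mM | 0.55 mM | 0.55 mM | 0.550 mM | 0.550 mM | 0.550 mM | 0.550 mM |
| remark | run made earlier | run made earlier | run made earlier | a stirred flask in which starting material is dosed at a steady rate over 12.0 min without added volume, worked up at 15 min | a single well-mixed tank run continuously and read at steady state, 15 min in it on average | a closed flask charged with all of it at once and left for 15 min | a stirred flask in which partner is dosed at a steady rate over 12.0 min without added volume, worked up at 15 min |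
| time |  |  |  | 15 min |  | 15 min | 15 min |

| run | time / min | target / % | trapped intermediate / % | side product / % |
|---|---|---|---|---|
| north-west | 4.00 | 50.0 | 0.7 | 33.7 |
| north-west | 8.00 | 51.2 | 0.8 | 39.8 |
| north-west | 12.0 | 51.1 | 0.8 | 41.5 |
| north-west | 15.0 | 51.4 | 0.1 | 42.6 |
| west | 3.00 | 52.1 | 0.1 | 27.9 |
| west | 6.00 | 54.4 | 0.7 | 35.7 |
| west | 10.0 | 54.8 | 0.4 | 37.2 |
| west | 12.0 | 55.3 | 0.9 | 37.2 |
| north-east | 1.00 | 31.0 | 0 | 11.0 |
| north-east | 2.00 | 45.4 | 0.3 | 21.5 |
| north-east | 5.00 | 52.5 | 0.4 | 35.5 |
| north-east | 12.0 | 53.4 | 0.9 | 39.3 |

(scatter of a reading: 0.3 percentage points)

- the stated concentrations are those of everything mixed, before any reaction; amounts are the same in each set-up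
- the feed brings no volume worth counting
- the earlier runs were made in a closed, stirred flask

1. the set-up with the highest share of target in all that became target or trapped intermediate or side product or isomer of the product, at the outlet or at the end ("none" if the first two lie within 2 percentage points) (Tuesday's / Saturday's / Friday's / Wednesday's / none)
2. share of target in all that became target or trapped intermediate or side product or isomer of the product, at the outlet or at the end, Tuesday's
3. share of target in all that became target or trapped intermediate or side product or isomer of the product, at the outlet or at the end, Saturday's
4. share of target in all that became target or trapped intermediate or side product or isomer of the product, at the outlet or at the end, Friday's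
5. share of target in all that became target or trapped intermediate or side product or isomer of the product, at the outlet or at the end, Wednesday's

At the bench I would read 2.00 equivalents as plenty. In the north-west run target took 5.65 mM, a quarter of the partner charged, so by that rule of thumb [partner] should have stayed near 16.3 mM, and slow dosing of starting material should cost nothing.

The border shows in the selectivity factor, target gained per side product gained, which I took to follow [partner]. Up to 1.00 min in the north-east run it read 2.82. From there to 2.00 min it fell to half. The middles of those intervals lie 1.00 min apart, and that spacing is my partner half-life, a reading with the runs' scatter. From 4.00 min to 15.0 min in the north-west run the factor read 0.157, which, scaled on the charge, gave me an estimate of [partner] near 1.23 mM.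

Tuesday's feed lasts 12.0 half-lives, far longer, so 8.33% of its starting material arrives inside the first. Letting the factor fall as 2.82 over one plus the half-lives elapsed, taking the share as factor over one plus factor, and averaging over the feed, I reckoned Tuesday's at 33.4%. Friday's has the north-west charge, whose run ended at 51.4% of target, so I put Friday's above Tuesday's.

The forecast gave Tuesday's 50.5% (46% to 58%), Saturday's 46%, Friday's 51.5%, Wednesday's 20% and best none, holding that “Tuesday's has low A but slightly lower partner during consumption”. My Tuesday's stood lower, and there I differed from the forecast.

The flasks gave Tuesday's 23.5%, Saturday's 43.5%, Friday's 51.4%, Wednesday's 31.2%, best Friday's.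

    starting material → open intermediate (k = 0.0322 /s)
    partner + open intermediate → target (k = 1.24 /M/s)
    2 partner → homo product (k = 0.507 /M/s)
    open intermediate + capture agent → trapped intermediate (k = 0.151 /M/s)
    open intermediate → side product (k = 0.00508 /s)
    target ⇌ isomer of the product (K = 0.120, k = 9.86 × 10⁻⁴ /s)

Tuesday's fell 27 percentage points under the forecast and also under my figure. At the end of its feed, 12.0 half-lives in, [partner] stood at 2.23% of its charge beside 9.53 mM of homo product. The neighbour is Friday's flask read at 4.0 min, which is 4.00 half-lives. The fall I used for Tuesday's, one over one plus the half-lives, gives 20.0% of the partner; that neighbour flask held 9.46%, with target at 49.9% and 11.4% of the starting material as open intermediate.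

(The readings come from a simulation with made-up constants; noise was put on by code.)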